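## Structural features

The target is an unsymmetrical dimer of two 2-arylchromane-3,4-diols (flavan-3,4-diols). Each half has a benzo ring A with hydroxyls at C7 and C8, a pyran ring C (O1, C2, C3, C4, C4a, C8a) and a 4-hydroxyphenyl ring B on C2; the halves are joined by the biaryl bond C6–C6' between the two rings A. Each ring C carries three contiguous stereocentres: C2 and C3 are (R,R) and cis in both halves, while C4 is (R) in one half (3,4-cis, all-cis) and (S) in the other (3,4-trans). The biaryl axis has only one oxygen substituent ortho to it on each ring and is not a stereogenic element. The fragile groups are the benzylic C4 hydroxyls (C4 is para to the C7 oxygen and joined through C8a to O1, so it ionises easily), the benzylic C2–O1 ether para to the ring B oxygen, and the air-sensitive trioxygenated rings A; acid must be avoided once C4 is oxygenated, and the phenols must be freed last under neutral conditions. The real difficulty is to build two fully substituted rings A around a central biaryl, to set the 2,3-cis relationship twice, and then to tell two almost identical halves apart at C4. The key step exploits the fact that C4a of each ring A is the only free position ortho to the ether oxygen O1 and lies para to the C7 oxygen. An aryl ether that already carries C2 and C3 can therefore close ring C last through the C4–C4a bond, and the C6–C6' axis allows this on both halves at once.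

## Logic of the disconnections

23 ⇒ 22. The four benzyl–oxygen bonds on the rings A are cut last. The trioxygenated rings stay masked until the final, neutral operation, and a free C7 phenol never meets acid or base while C4 carries oxygen. The forward step must cleave aryl benzyl ethers without hydrogenolysing the benzylic C4–O and C2–O1 bonds.

22 ⇒ 21. The acyl–oxygen bonds of the two ring B pivalates and of the cyclic carbonate are cut together. One methanolysis removes every ester while ring A is still etherified. The base must be mild enough that the ring B phenoxide does not open the C2–O1 bond.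

21 ⇒ 19. Both C4–O bonds are cut, which returns C4 to a methylene group in each half. This removes two stereocentres and the only difference between the halves except for one carbonate. The forward step must take hydride from both C4 positions and deliver oxygen cis from the carbonate in one half and trans from water in the other, without over-oxidation.

19 ⇒ 18. One carbonate O–C bond is cut, giving a C2-symmetric diol. This is the only desymmetrising event; it is statistical and must be run so that 18 is recovered and recycled.

18 ⇒ 16. The two C4–C4a bonds are cut, opening both rings C to terminal epoxides on a bis(aryl ether). C4a is the most nucleophilic reachable carbon of each ring A, and C2 and C3 can be brought in as a finished, enantiopure three-carbon unit. Two rings and two skeletal bonds form in one isomerisation, with no new stereocentre. The closure must be 6-endo at the CH2 carbon, and the benzylic C2–O1 bond must survive the activation. The arms of 16 are (R) at the benzylic carbon and (R) at the oxirane carbon (threo), which maps onto (2R,3R) in 18 without change.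

16 ⇒ 8 + 14. The two O1–C2 bonds are cut, giving a symmetric biphenyldiol and two molecules of one epoxy alcohol. The forward etherification must invert the benzylic carbinol cleanly, so 14 must be the erythro (anti) isomer and C2 must not ionise. The pivalate on ring B serves this purpose here and again in the key step.

14 ⇒ 13 ⇒ 11 + 12, and 11 ⇒ 9 + 10. The oxirane C–O bonds are cut back to a racemic aryl vinyl carbinol. One kinetic resolution with epoxidation sets both C3 and the carbinol centre. The carbinol comes from C–C bond formation between an aldehyde and a vinyl nucleophile, and the ester from acylation of the phenol. The vinyl addition must prefer the aldehyde over the hindered ester.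

8 ⇒ 6 ⇒ 4 + 5, then 5 ⇒ 4 ⇒ 3 ⇒ 1. The two phenolic C–O bonds of 8 are traced to formyl groups. The biaryl bond is cut into an aryl bromide and the aryl boronate made from the same bromide, so one building block serves both rings A. The benzyl ethers go back to a catechol and the formyl group to a C–H bond. The position of the biaryl bond is fixed by the bromine already present in 1, and the position of the later phenol by the only free site ortho to a hydroxyl. No step depends on the ortho/para selectivity of a phenol coupling or halogenation. The price is a longer sequence than a direct oxidative coupling of a dialkoxyphenol.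

## Other disconnections considered

Alternative 1: The second ring A is cut at C8a–C8, C6–C7 and C4a–C8a, leading back to the aryl diazo enone A1 (the finished, protected all-cis half with the diazo ketone on C6) and di-tert-butoxyethyne A2. In the forward direction A1 would be irradiated with A2. Wolff rearrangement, [2+2] cycloaddition, four-electron ring opening, six-electron ring closure and tautomerisation would follow in one flask and end at the phenol A3.
- In its favour: the hexasubstituted ring is assembled with unambiguous regiochemistry, and the biaryl bond needs no coupling. The halves are made one after the other, so their C4 configurations can be set independently; on this point it is better than the chosen plan, which needs a statistical mono-acylation.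
- Against it: a half carrying three stereocentres and a protected benzylic diol must survive diazo transfer and photolysis. After A3 the second ring C still lacks O1–C2, C2–C3 and all three stereocentres. The tert-butyl ethers of A3 need acid for removal, which a flavan-3,4-diol tolerates poorly.
- Comparison: structurally it ignores the near-symmetry that the chosen plan uses twice. Mechanistically it is a pericyclic cascade instead of a cationic aromatic substitution. In step economy it is clearly longer and linear.

Alternative 2: O1–C2 and C3–C4 are cut in both halves, giving the bis-salicylaldehyde A4 and two molecules of 4-(benzyloxy)cinnamaldehyde A5. Under a secondary-amine catalyst of the diarylprolinol silyl ether class, iminium activation of A5, oxa-Michael addition of each phenol, enamine-mediated aldol condensation with the neighbouring formyl group and dehydration would give the bis(2H-chromene-3-carbaldehyde) A6.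
- In its favour: it is two-directional like the chosen plan (equal). C2 is set by a catalyst with neither resolution nor inversion, which is better than a kinetic resolution that discards half of the carbinol.
- Against it: A6 carries a formyl carbon on C3 that the target does not contain; it must be excised and replaced by oxygen. C3 and C4 are still without stereochemistry, and additions to the C3=C4 bond would be expected anti to the C2 aryl group, which leads to the 2,3-trans series and not the 2,3-cis one needed. The oxa-Michael step is reversible for electron-rich 2-aryl groups, so the C2 configuration is at risk.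
- Comparison: the structure is reached faster up to ring closure, but more steps would follow it than the four that follow 18.

Alternative 3: Only the two C4–O bonds are cut, leading back to the mono-carbonate A7. Anodic oxidation in wet acetonitrile would remove two electrons and a proton at each C4; the carbonate oxygen would close cis in one half and water would add trans in the other, giving A8.
- In its favour: the selectivity elements are those of step 12 of the chosen plan (equal), and no stoichiometric quinone is spent (better in reagent economy).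
- Against it: as a strategic cut it builds no skeleton, so the whole bis-flavan must come from elsewhere. With benzyl ethers on ring B the C2–H bond and the ether methylenes lie close in potential to C4–H, and the benzylic alcohol formed is itself oxidisable at the electrode.
- Comparison: the chosen plan contains the same idea with DDQ, which selects C4–H by hydride transfer within a donor–acceptor complex, and with pivalates that deactivate ring B. The step count is equal; the chemoselectivity is expected to be better with DDQ.

Key step: step 10

Remark: 3-bromocatechol is taken as a catalogue compound, and in step 12 the half with the free 3-hydroxyl is taken to be oxidised first because the carbonate lowers the hydride-donor ability of its own C4–H; the other order leads to the same product 21.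

## Route

Step 1
Reactants: 1 3-bromocatechol
Product: 3 4-bromo-2,3-dihydroxybenzaldehyde, via hydroxymethyl catechol 2 (not isolated)
Conditions: MgCl2, Et3N, (CH2O)n, MeCN, reflux; then 1 M HCl
Reagents that add atoms: paraformaldehyde (formaldehyde) C=O
Why: Magnesium-mediated ortho-formylation of a phenol (Casnati–Skattebøl): the magnesium phenoxide delivers formaldehyde to the only free carbon ortho to a hydroxyl, which is para to bromine, and the benzylic alkoxide 2 passes hydride to a second formaldehyde. The substitution pattern of ring A is thereby fixed without any ortho/para choice.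

Step 2
Reactants: 3 4-bromo-2,3-dihydroxybenzaldehyde
Product: 4 2,3-bis(benzyloxy)-4-bromobenzaldehyde
Conditions: BnBr, K2CO3, DMF, 60 °C
Reagents that add atoms: benzyl bromide BrCc1ccccc1
Why: Williamson etherification of both phenols; the aldehyde and the aryl bromide are inert to carbonate and benzyl bromide.

Step 3
Reactants: 4 2,3-bis(benzyloxy)-4-bromobenzaldehyde
Product: 5 2,3-bis(benzyloxy)-4-(4,4,5,5-tetramethyl-1,3,2-dioxaborolan-2-yl)benzaldehyde
Conditions: B2pin2 (1.1 equiv), Pd(dppf)Cl2 (3 mol %), KOAc, 1,4-dioxane, 90 °C
Reagents that add atoms: bis(pinacolato)diboron CC1(C)OB(OC1(C)C)B1OC(C)(C)C(C)(C)O1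
Why: Miyaura borylation: oxidative addition of the aryl bromide to zerovalent palladium, acetate-assisted transmetalation with the diboron reagent and reductive elimination give the aryl boronate. The formyl group activates the bromide, is not enolisable and is inert to the weak acetate base, as are the benzyl ethers.

Step 4
Reactants: 4 2,3-bis(benzyloxy)-4-bromobenzaldehyde; 5 2,3-bis(benzyloxy)-4-(4,4,5,5-tetramethyl-1,3,2-dioxaborolan-2-yl)benzaldehyde
Product: 6 2,2',3,3'-tetrakis(benzyloxy)biphenyl-4,4'-dicarbaldehyde
Conditions: Pd(OAc)2 (3 mol %), SPhos (6 mol %), K3PO4, toluene/H2O (10:1), 90 °C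
Reagents that add atoms: none
Why: Suzuki–Miyaura cross-coupling of boronate 5 with a second molecule of bromide 4, so that the C6–C6' bond forms exactly where bromine and boron stood. The dialkylbiarylphosphine ligand is chosen because the new bond carries one ortho benzyloxy group on each ring.

Step 5
Reactants: 6 2,2',3,3'-tetrakis(benzyloxy)biphenyl-4,4'-dicarbaldehyde
Product: 8 2,2',3,3'-tetrakis(benzyloxy)biphenyl-4,4'-diol, via bis-formate 7 (not isolated)
Conditions: mCPBA, CH2Cl2, 0 °C → rt; then K2CO3 (cat.), MeOH, rt
Reagents that add atoms: mCPBA OOC(=O)c1cccc(Cl)c1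
Why: Baeyer–Villiger (Dakin-type) oxidation: the electron-rich aryl groups with ortho alkoxy substituents migrate in preference to hydride, and the aryl formates are methanolysed in the same flask. Benzyl ethers are stable to the peracid.

Step 6
Reactants: 9 4-hydroxybenzaldehyde; 10 pivaloyl chloride
Product: 11 4-formylphenyl pivalate
Conditions: Et3N, DMAP (cat.), CH2Cl2, 0 °C → rt
Reagents that add atoms: none
Why: Acylation of the phenol; the pivalate later makes ring B electron-poor enough to keep C2 from ionising and is hindered enough to survive the Grignard step.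

Step 7
Reactants: 11 4-formylphenyl pivalate; 12 vinylmagnesium bromide
Product: 13 rac-4-(1-hydroxyprop-2-en-1-yl)phenyl pivalate
Conditions: THF, −78 °C; aq. NH4Cl
Reagents that add atoms: none
Why: Grignard 1,2-addition; at low temperature the aldehyde reacts far faster than the hindered aryl pivalate. The new carbinol centre is racemic and is resolved in the next step.

Step 8
Reactants: 13 rac-4-(1-hydroxyprop-2-en-1-yl)phenyl pivalate
Product: 14 4-{(S)-hydroxy[(2R)-oxiran-2-yl]methyl}phenyl pivalate (erythro, anti)
Conditions: Ti(OiPr)4 (15 mol %), L-(+)-DIPT (18 mol %), t-BuOOH (0.45 equiv), 4 Å MS, CH2Cl2, −20 °C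
Reagents that add atoms: tert-butyl hydroperoxide CC(C)(C)OO
Why: Sharpless kinetic resolution with epoxidation: with L-(+)-tartrate the (R)-carbinol is the fast-reacting enantiomer and is epoxidised on the alkene face that gives the erythro (anti) epoxy alcohol, which sets the oxirane carbon (R). The carbinol descriptor changes from (R) to (S) only because the oxirane outranks the aryl group. The (S)-alcohol stays behind and is separated, and the reaction is stopped below half conversion so that the product is enantiomerically enriched.

Step 9
Reactants: 8 2,2',3,3'-tetrakis(benzyloxy)biphenyl-4,4'-diol; 14 4-{(S)-hydroxy[(2R)-oxiran-2-yl]methyl}phenyl pivalate (2.4 equiv)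
Product: 16 2,2',3,3'-tetrakis(benzyloxy)-4,4'-bis{(R)-[(2R)-oxiran-2-yl][4-(pivaloyloxy)phenyl]methoxy}biphenyl (threo in each arm), via mono-ether 15 (not isolated)
Conditions: PPh3, DIAD, toluene/THF, 0 °C → rt
Reagents that add atoms: none
Why: Double Mitsunobu etherification: each phenol displaces the alkoxyphosphonium group by SN2 with inversion, turning the erythro alcohol into the threo ether with C2 (R). The para-pivaloyloxy group and the adjacent oxirane disfavour ionisation. Coupling two units also purifies the product statistically, because the minor enantiomer of 14 ends mostly in a separable diastereomer.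

Step 10
Reactants: 16 2,2',3,3'-tetrakis(benzyloxy)-4,4'-bis{(R)-[(2R)-oxiran-2-yl][4-(pivaloyloxy)phenyl]methoxy}biphenyl
Product: 18 6,6'-bi[(2R,3R)-7,8-bis(benzyloxy)-3-hydroxy-2-(4-pivaloyloxyphenyl)chromane] (2,3-cis in both halves), via mono-cyclised epoxide 17 (not isolated)
Conditions: HFIP/CH2Cl2 (4:1, 0.02 M), 25 → 45 °C
Reagents that add atoms: none
Why: HFIP hydrogen-bonds to each oxirane oxygen and polarises the C4–O bond; C4a of the adjoining ring A (ortho to O1, para to the C7 benzyloxy group) attacks the CH2 carbon from the side opposite the leaving oxygen, and the arenium ion loses its proton to leave the C3 hydroxyl. The closest known reaction type is the intramolecular Friedel–Crafts epoxy-arene cyclisation of aryl glycidyl ethers to chroman-3-ols. Each ring C (O1, C2, C3, C4, C4a, C8a) is closed in the 6-endo mode with respect to the oxirane by the C4–C4a bond; the 5-exo alternative at C3 would give a 3-(hydroxymethyl)dihydrobenzofuran. No stereocentre is created: C2 and C3 are spectators, so the threo ether–epoxide relationship of 16 appears unchanged as the 2,3-cis (2R,3R) relationship of 18. Attack at the terminal carbon is secured by the unhindered CH2 group and by the inductively deactivated, more hindered C3. Attack by C4a alone follows because C8 is blocked by its benzyl ether and C5 cannot be reached by the three-atom tether, while an oxonium ion formed by the C8 ether oxygen cannot lose benzyl in the non-nucleophilic medium and reverts. The C2–O1 bond is kept intact by the para-pivaloyloxy group on ring B, which destabilises the benzylic cation. The two closures are independent, and 17 reacts on under the same conditions.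

Step 11
Reactants: 18 6,6'-bi[(2R,3R)-7,8-bis(benzyloxy)-3-hydroxy-2-(4-pivaloyloxyphenyl)chromane]
Product: 19 mono(tert-butyl carbonate) of 18 at one O3
Conditions: Boc2O (0.7 equiv), DMAP (0.2 equiv), CH2Cl2, 0 °C → rt; recovered 18 recycled
Reagents that add atoms: di-tert-butyl dicarbonate CC(C)(C)OC(=O)OC(=O)OC(C)(C)C
Why: DMAP-catalysed carbonate formation on a secondary alcohol; the two hydroxyls are remote and equivalent, so the outcome is statistical. A deficit of reagent keeps the bis-carbonate low and leaves mainly 19 and recyclable 18.

Step 12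
Reactants: 19 mono(tert-butyl carbonate) of 18 at one O3
Product: 21 tetra-O-benzyl di-O-pivaloyl bis-flavan with a 3,4-cis cyclic carbonate in the all-cis half and a 2,3-cis-3,4-trans diol in the other half, via trans-diol carbonate 20 (not isolated)
Conditions: DDQ (2.4 equiv), CH2Cl2/pH 7 phosphate buffer (10:1), 0 °C → rt
Reagents that add atoms: water O
Why: Proposed new method: DDQ removes hydride from each benzylic C4–H (para to the C7 ether oxygen and joined through C8a to O1) to give an oxygen-stabilised cation; in the carbonate half the Boc carbonyl oxygen closes a five-membered ring on C4 from the face of the C3 oxygen and tert-butyl leaves as isobutene, which can only give the 3,4-cis-fused carbonate, whereas in the other half water adds anti to the axial free 3-hydroxyl and gives the 3,4-trans diol. The closest known reaction types are the DDQ oxidation of benzyl-protected flavan-3-ols at C4 with capture by alcohols or water (3,4-trans in the 2,3-cis series) and the participation of tert-butyl carbonates in cation-terminated cyclisations to cyclic carbonates.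

Step 13
Reactants: 21 carbonate/trans-diol bis-flavan
Product: 22 7,7',8,8'-tetra-O-benzyl ether of 23
Conditions: K2CO3, MeOH/THF (2:1), 0 °C → rt; aq. NH4Cl
Reagents that add atoms: none
Why: Base-catalysed transesterification cleaves both aryl pivalates and the cyclic carbonate in one operation. Ring A is still etherified, so no C7 phenoxide can expel the C4 hydroxyl, and the short, cold treatment keeps the ring B phenoxide from opening the C2–O1 bond.

Step 14
Reactants: 22 7,7',8,8'-tetra-O-benzyl ether of 23
Product: 23 (2R,3R,4R)-6-[(2R,3R,4S)-3,4,7,8-tetrahydroxy-2-(4-hydroxyphenyl)chroman-6-yl]-2-(4-hydroxyphenyl)chromane-3,4,7,8-tetrol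
Conditions: H2 (1 atm), 10% Pd/C, EtOAc/MeOH (1:1), rt; filtration and concentration under argon
Reagents that add atoms: none
Why: Hydrogenolysis of aryl benzyl ethers, which is much faster than reduction of a secondary benzylic alcohol in a neutral medium, as in the debenzylation of catechol ethers that carry benzylic hydroxyls. No acid is present, so C4 does not ionise, and the six stereocentres are untouched.

## Compound list

1 | 3-bromocatechol | Oc1cccc(Br)c1O | starting material
2 | 3-bromo-6-(hydroxymethyl)benzene-1,2-diol | OCc1ccc(Br)c(O)c1O | intermediate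
3 | 4-bromo-2,3-dihydroxybenzaldehyde | O=Cc1ccc(Br)c(O)c1O | intermediate
4 | 2,3-bis(benzyloxy)-4-bromobenzaldehyde | O=Cc1ccc(Br)c(OCc2ccccc2)c1OCc1ccccc1 | intermediate
5 | 2,3-bis(benzyloxy)-4-(4,4,5,5-tetramethyl-1,3,2-dioxaborolan-2-yl)benzaldehyde | O=Cc1ccc(B2OC(C)(C)C(C)(C)O2)c(OCc2ccccc2)c1OCc1ccccc1 | intermediate
6 | 2,2',3,3'-tetrakis(benzyloxy)biphenyl-4,4'-dicarbaldehyde | O=Cc1ccc(-c2ccc(C=O)c(OCc3ccccc3)c2OCc2ccccc2)c(OCc2ccccc2)c1OCc1ccccc1 | intermediate
7 | 2,2',3,3'-tetrakis(benzyloxy)biphenyl-4,4'-diyl diformate | O=COc1ccc(-c2ccc(OC=O)c(OCc3ccccc3)c2OCc2ccccc2)c(OCc2ccccc2)c1OCc1ccccc1 | intermediate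
8 | 2,2',3,3'-tetrakis(benzyloxy)biphenyl-4,4'-diol | Oc1ccc(-c2ccc(O)c(OCc3ccccc3)c2OCc2ccccc2)c(OCc2ccccc2)c1OCc1ccccc1 | intermediate
9 | 4-hydroxybenzaldehyde | O=Cc1ccc(O)cc1 | starting material
10 | pivaloyl chloride | CC(C)(C)C(Cl)=O | starting material
11 | 4-formylphenyl pivalate | CC(C)(C)C(=O)Oc1ccc(C=O)cc1 | intermediate
12 | vinylmagnesium bromide | C=C[Mg]Br | starting material
13 | rac-4-(1-hydroxyprop-2-en-1-yl)phenyl pivalate (racemic) | CC(C)(C)C(=O)Oc1ccc(cc1)C(O)C=C | intermediate
14 | 4-{(S)-hydroxy[(2R)-oxiran-2-yl]methyl}phenyl pivalate | CC(C)(C)C(=O)Oc1ccc(cc1)[C@H](O)[C@H]1CO1 | intermediate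
15 | 2,2',3,3'-tetrakis(benzyloxy)-4'-{(R)-[(2R)-oxiran-2-yl][4-(pivaloyloxy)phenyl]methoxy}biphenyl-4-ol | CC(C)(C)C(=O)Oc1ccc(cc1)[C@@H](Oc1c(OCc2ccccc2)c(OCc2ccccc2)c(cc1)-c1ccc(O)c(OCc2ccccc2)c1OCc1ccccc1)[C@H]1CO1 | intermediate
16 | 2,2',3,3'-tetrakis(benzyloxy)-4,4'-bis{(R)-[(2R)-oxiran-2-yl][4-(pivaloyloxy)phenyl]methoxy}biphenyl | CC(C)(C)C(=O)Oc1ccc(cc1)[C@@H](Oc1c(OCc2ccccc2)c(OCc2ccccc2)c(cc1)-c1ccc(O[C@H](c2ccc(OC(=O)C(C)(C)C)cc2)[C@H]2CO2)c(OCc2ccccc2)c1OCc1ccccc1)[C@H]1CO1 | intermediate
17 | half-cyclised compound: (2R,3R)-2,3-cis-flavan-3-ol in one half, (R,R) aryl ether epoxide arm on the other ring A | CC(C)(C)C(=O)Oc1ccc(cc1)[C@H]1Oc2c(cc(-c3ccc(O[C@H](c4ccc(OC(=O)C(C)(C)C)cc4)[C@H]4CO4)c(OCc4ccccc4)c3OCc3ccccc3)c(OCc3ccccc3)c2OCc2ccccc2)C[C@H]1O | intermediate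
18 | 6,6'-bi[(2R,3R)-7,8-bis(benzyloxy)-3-hydroxy-2-(4-pivaloyloxyphenyl)chromane], 2,3-cis in both halves | CC(C)(C)C(=O)Oc1ccc(cc1)[C@H]1Oc2c(cc(-c3cc4c(c(OCc5ccccc5)c3OCc3ccccc3)O[C@H](c3ccc(OC(=O)C(C)(C)C)cc3)[C@H](O)C4)c(OCc3ccccc3)c2OCc2ccccc2)C[C@H]1O | intermediate
19 | mono(tert-butyl carbonate) of 18 at one O3 (free 3-hydroxyl in the other half) | CC(C)(C)C(=O)Oc1ccc(cc1)[C@H]1Oc2c(cc(-c3cc4c(c(OCc5ccccc5)c3OCc3ccccc3)O[C@H](c3ccc(OC(=O)C(C)(C)C)cc3)[C@H](O)C4)c(OCc3ccccc3)c2OCc2ccccc2)C[C@H]1OC(=O)OC(C)(C)C | intermediate
20 | 19 with a 3,4-trans diol (2R; 2,3-cis; 3,4-trans) in the half that carries no carbonate | CC(C)(C)C(=O)Oc1ccc(cc1)[C@H]1Oc2c(cc(-c3cc4c(c(OCc5ccccc5)c3OCc3ccccc3)O[C@H](c3ccc(OC(=O)C(C)(C)C)cc3)[C@H](O)[C@H]4O)c(OCc3ccccc3)c2OCc2ccccc2)C[C@H]1OC(=O)OC(C)(C)C | intermediate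
21 | tetra-O-benzyl di-O-pivaloyl bis-flavan: 3,4-cis cyclic carbonate (2R, all-cis) in one half, 3,4-trans diol (2R; 2,3-cis) in the other | CC(C)(C)C(=O)Oc1ccc(cc1)[C@H]1Oc2c(cc(-c3cc4c(c(OCc5ccccc5)c3OCc3ccccc3)O[C@H](c3ccc(OC(=O)C(C)(C)C)cc3)[C@H](O)[C@H]4O)c(OCc3ccccc3)c2OCc2ccccc2)[C@@H](OC(=O)O3)[C@H]13 | intermediate
22 | 7,7',8,8'-tetra-O-benzyl ether of 23 | Oc1ccc(cc1)[C@H]1Oc2c(cc(-c3cc4c(c(OCc5ccccc5)c3OCc3ccccc3)O[C@H](c3ccc(O)cc3)[C@H](O)[C@H]4O)c(OCc3ccccc3)c2OCc2ccccc2)[C@@H](O)[C@H]1O | intermediate
23 | (2R,3R,4R)-6-[(2R,3R,4S)-3,4,7,8-tetrahydroxy-2-(4-hydroxyphenyl)chroman-6-yl]-2-(4-hydroxyphenyl)chromane-3,4,7,8-tetrol | Oc1ccc([C@H]2Oc3c(cc(-c4cc5c(c(O)c4O)O[C@H](c4ccc(O)cc4)[C@H](O)[C@H]5O)c(O)c3O)[C@@H](O)[C@H]2O)cc1 | target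

## Step count and least certain steps

Total: 14 steps. Longest linear sequence: 11 steps (steps 1–5 and 9–14, from 1 to 23); the three-step branch 6–8 joins at step 9.

Step 12 (proposed new method). What may go wrong: water may capture the C4 cation of the carbonate half from the face anti to the carbonate before the carbonyl oxygen closes, which would give trans in both halves. The newly formed benzylic alcohol may also be oxidised further to the ketone. The fallback uses known chemistry, sets out from 18 and returns at 22. DDQ in wet CH2Cl2 on 18 gives the bis(3,4-trans-diol) F1. A limited amount of activated MnO2 then oxidises one benzylic C4 hydroxyl to the mono-4-ketone F2 (statistical, F1 recycled). NaBH4 in MeOH/THF at −40 °C delivers hydride anti to the axial 3-hydroxyl and gives the cis/trans tetraol dipivalate F3, and methanolysis of F3 under the conditions of step 13 gives 22.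

Step 10 (key step). What may go wrong: both closures must succeed in the same molecule. The half-cyclised 17 carries a free hydroxyl and is less soluble, so its remaining oxirane may be lost to addition of HFIP, to a hydride shift, or to ionisation at C2 before C4a attacks; a catalytic amount of BF3·OEt2 at low temperature is the first reserve. The fallback closes ring C once per molecule and joins the halves afterwards; it sets out from 4 and 14 and returns at 18. Baeyer–Villiger oxidation of 4 and methanolysis give, through the aryl formate F4, the bromophenol F5. Mitsunobu coupling of F5 with 14 gives the monomeric aryl ether epoxide F6, and closure in HFIP gives the 6-bromoflavan-3-ol F7. Reductive homocoupling of two molecules of F7 with the zerovalent nickel complex Ni(cod)2 and 2,2'-bipyridine in DMF at 60 °C gives 18.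

Step 9. What may go wrong: the second etherification at the hindered, ortho-alkoxylated phenol may be incomplete. Partial ionisation of the benzylic alkoxyphosphonium ion may erode the inversion, and the hydrazide may be alkylated in place of the phenol. The fallback sets out from 14 and 8 and returns at 16: MsCl and Et3N convert 14 with retention into the epoxy mesylate F8, which the bis-phenoxide of 8 (Cs2CO3, DMF, rt) displaces by Williamson substitution with inversion; at room temperature the activated benzylic sulfonate should react before the oxirane is opened.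

Step 8. What may go wrong: if conversion overshoots, the slow enantiomer is drawn into the product and its enantiomeric purity falls. Prolonged contact with the titanium alkoxide may also open the benzylic epoxy alcohol. The fallback takes the purity from the substrate side, sets out from 13 and returns at 14: resolution of 13 with D-(−)-DIPT and 0.6 equivalents of t-BuOOH leaves the (R)-allylic alcohol F9, while the (S)-enantiomer is consumed as the enantiomeric epoxy alcohol F10 (discarded). F9 is then epoxidised to completion with Ti(OiPr)4, L-(+)-DIPT and t-BuOOH (matched pair) to give 14.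

## Further compounds

F1 | step 12 | bis(3,4-trans-diol): 6,6'-bi[(2R)-2,3-cis-3,4-trans-7,8-bis(benzyloxy)-3,4-dihydroxy-2-(4-pivaloyloxyphenyl)chromane] | CC(C)(C)C(=O)Oc1ccc(cc1)[C@H]1Oc2c(cc(-c3cc4c(c(OCc5ccccc5)c3OCc3ccccc3)O[C@H](c3ccc(OC(=O)C(C)(C)C)cc3)[C@H](O)[C@H]4O)c(OCc3ccccc3)c2OCc2ccccc2)[C@H](O)[C@H]1O
F2 | step 12 | mono-4-ketone of F1 (3-hydroxy-4-oxo in one half, 3,4-trans diol in the other) | CC(C)(C)C(=O)Oc1ccc(cc1)[C@H]1Oc2c(cc(-c3cc4c(c(OCc5ccccc5)c3OCc3ccccc3)O[C@H](c3ccc(OC(=O)C(C)(C)C)cc3)[C@H](O)[C@H]4O)c(OCc3ccccc3)c2OCc2ccccc2)C(=O)[C@H]1O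
F3 | step 12 | tetraol dipivalate: all-cis 3,4-diol in one half, 3,4-trans diol in the other, ring A benzyl ethers | CC(C)(C)C(=O)Oc1ccc(cc1)[C@H]1Oc2c(cc(-c3cc4c(c(OCc5ccccc5)c3OCc3ccccc3)O[C@H](c3ccc(OC(=O)C(C)(C)C)cc3)[C@H](O)[C@H]4O)c(OCc3ccccc3)c2OCc2ccccc2)[C@@H](O)[C@H]1O
F4 | step 10 | 2,3-bis(benzyloxy)-4-bromophenyl formate | O=COc1ccc(Br)c(OCc2ccccc2)c1OCc1ccccc1
F5 | step 10 | 2,3-bis(benzyloxy)-4-bromophenol | Oc1ccc(Br)c(OCc2ccccc2)c1OCc1ccccc1
F6 | step 10 | 4-{(R)-[2,3-bis(benzyloxy)-4-bromophenoxy][(2R)-oxiran-2-yl]methyl}phenyl pivalate | CC(C)(C)C(=O)Oc1ccc(cc1)[C@@H](Oc1ccc(Br)c(OCc2ccccc2)c1OCc1ccccc1)[C@H]1CO1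
F7 | step 10 | (2R,3R)-7,8-bis(benzyloxy)-6-bromo-2-(4-pivaloyloxyphenyl)chroman-3-ol | CC(C)(C)C(=O)Oc1ccc(cc1)[C@H]1Oc2c(cc(Br)c(OCc3ccccc3)c2OCc2ccccc2)C[C@H]1O
F8 | step 9 | 4-{(S)-(methanesulfonyloxy)[(2R)-oxiran-2-yl]methyl}phenyl pivalate | CC(C)(C)C(=O)Oc1ccc(cc1)[C@H](OS(C)(=O)=O)[C@H]1CO1
F9 | step 8 | 4-[(1R)-1-hydroxyprop-2-en-1-yl]phenyl pivalate | CC(C)(C)C(=O)Oc1ccc(cc1)[C@H](O)C=C
F10 | step 8 | 4-{(R)-hydroxy[(2S)-oxiran-2-yl]methyl}phenyl pivalate | CC(C)(C)C(=O)Oc1ccc(cc1)[C@@H](O)[C@@H]1CO1
A1 | alternative 1 | aryl diazo enone on C6 of the silylene-protected all-cis half | c1ccccc1COc1ccc(cc1)[C@H]1Oc2c(cc(C(=[N+]=[N-])C(=O)/C=C/C(OC)OC)c(OCc3ccccc3)c2OCc2ccccc2)[C@@H](O[Si](C(C)(C)C)(C(C)(C)C)O3)[C@H]13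
A2 | alternative 1 | di-tert-butoxyethyne | CC(C)(C)OC#COC(C)(C)C
A3 | alternative 1 | all-cis half joined at C6 to the new ring A (C8a phenol, C7 and C8 tert-butyl ethers, C4a dimethyl acetal) | c1ccccc1COc1ccc(cc1)[C@H]1Oc2c(cc(-c3cc(C(OC)OC)c(O)c(OC(C)(C)C)c3OC(C)(C)C)c(OCc3ccccc3)c2OCc2ccccc2)[C@@H](O[Si](C(C)(C)C)(C(C)(C)C)O3)[C@H]13
A4 | alternative 2 | 2,2',3,3'-tetrakis(benzyloxy)-4,4'-dihydroxybiphenyl-5,5'-dicarbaldehyde | O=Cc1cc(-c2cc(C=O)c(O)c(OCc3ccccc3)c2OCc2ccccc2)c(OCc2ccccc2)c(OCc2ccccc2)c1O
A5 | alternative 2 | (E)-4-(benzyloxy)cinnamaldehyde | O=C/C=C/c1ccc(OCc2ccccc2)cc1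
A6 | alternative 2 | 6,6'-linked bis[7,8-bis(benzyloxy)-2-(4-benzyloxyphenyl)-2H-chromene-3-carbaldehyde] | c1ccccc1COc1ccc(cc1)[C@H]1Oc2c(cc(-c3cc4c(c(OCc5ccccc5)c3OCc3ccccc3)O[C@H](c3ccc(OCc5ccccc5)cc3)C(C=O)=C4)c(OCc3ccccc3)c2OCc2ccccc2)C=C1C=O
A7 | alternative 3 | hexa-O-benzyl 6,6'-bi(2,3-cis-flavan-3-ol) carrying one tert-butyl carbonate on O3 | c1ccccc1COc1ccc(cc1)[C@H]1Oc2c(cc(-c3cc4c(c(OCc5ccccc5)c3OCc3ccccc3)O[C@H](c3ccc(OCc5ccccc5)cc3)[C@H](O)C4)c(OCc3ccccc3)c2OCc2ccccc2)C[C@H]1OC(=O)OC(C)(C)C
A8 | alternative 3 | hexa-O-benzyl target with a 3,4-cis cyclic carbonate in one half and a 3,4-trans diol in the other | c1ccccc1COc1ccc(cc1)[C@H]1Oc2c(cc(-c3cc4c(c(OCc5ccccc5)c3OCc3ccccc3)O[C@H](c3ccc(OCc5ccccc5)cc3)[C@H](O)[C@H]4O)c(OCc3ccccc3)c2OCc2ccccc2)[C@@H](OC(=O)O3)[C@H]13
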